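## Retrosynthetic overview

1. Target 13 ⇒ C6–O bond: α-face, anti-Markovnikov hydroacyloxylation of the C5=C6 alkene of dienal 10 with 4-acetoxybenzoic acid 11 (new photoredox step; sets C5–H and C6–O together), then loss of the phenol acetate.
2. 10 ⇒ ester 8 (C14 ester to CHO) ⇒ ketone 7 by 1,2-addition of isopropyl (sets C4).
3. 7 ⇒ dienone 3 + vinyldiazoacetate 5 by enantioselective cyclopropanation/Cope ([4+3]); this sets C1 and closes the seven-membered ring onto the purchased five-membered ring.
4. 3 ⇒ bromoenone 1 + vinylboronate 2; 5 ⇒ methyl but-3-enoate 4.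

Assumption: 1, 2, 4, 11 and Rh2(S-DOSP)4 are purchased; atom labels follow daucane numbering (C1 angular quaternary carbon, C4 carbinol, C5 ring-fusion CH, C6 ester-bearing carbon, C8 formyl-bearing carbon, C14 formyl carbon), and α means the face opposite the angular methyl.

## Route

Step 1
Reactants: 1 2-bromo-3-methylcyclopent-2-en-1-one; 2 2-ethenyl-4,4,5,5-tetramethyl-1,3,2-dioxaborolane
Product: 3 2-ethenyl-3-methylcyclopent-2-en-1-one
Conditions: Pd(dppf)Cl2 (3 mol%), K3PO4 (3 equiv), 1,4-dioxane/H2O (5:1), 80 °C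
Reagents that add atoms: none
Why: Suzuki–Miyaura coupling of an α-bromoenone with a vinylboronate is routine and gives the cross-conjugated diene without creating a stereocentre.

Step 2
Reactants: 4 methyl but-3-enoate
Product: 5 methyl 2-diazobut-3-enoate
Conditions: p-ABSA (1.2 equiv), DBU (1.3 equiv), MeCN, 0 °C; used at once as a cold hexanes solution
Reagents that add atoms: 4-acetamidobenzenesulfonyl azide (p-ABSA), CC(=O)Nc1ccc(cc1)S(=O)(=O)N=[N+]=[N-]
Why: Regitz diazo transfer to the doubly activated (allylic, α-ester) CH2 gives the vinyldiazoacetate; no stereocentre is formed.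

Step 3
Reactants: 3 2-ethenyl-3-methylcyclopent-2-en-1-one; 5 methyl 2-diazobut-3-enoate
Product: 7 methyl (8aR)-8a-methyl-3-oxo-1,2,3,5,8,8a-hexahydroazulene-6-carboxylate, via cis-divinylcyclopropane 6 (not isolated)
Conditions: Rh2(S-DOSP)4 (1 mol%), hexanes, −40 °C → rt, 5 (2.5 equiv) added over 2 h; then PhMe, 90 °C
Reagents that add atoms: none
Why: Tandem cyclopropanation/Cope rearrangement (formal [4+3] cycloaddition) of a donor/acceptor vinylcarbenoid: the chiral dirhodium carboxylate selects the enantioface of the terminal vinyl group to give 6, and its boat Cope rearrangement passes that chirality to C1, giving the (R) methyl-bearing quaternary centre while forming the C7–C8 and C1–C10 bonds.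

Step 4
Reactants: 7 methyl (8aR)-8a-methyl-3-oxo-1,2,3,5,8,8a-hexahydroazulene-6-carboxylate
Product: 8 methyl (3R,8aR)-3-hydroxy-8a-methyl-3-(propan-2-yl)-1,2,3,5,8,8a-hexahydroazulene-6-carboxylate
Conditions: i-PrMgCl·LiCl (1.5 equiv), LaCl3·2LiCl (1.0 equiv), THF, −78 → −30 °C; sat. aq NH4Cl
Reagents that add atoms: isopropylmagnesium chloride, CC(C)[Mg]Cl
Why: Lanthanum-promoted Grignard 1,2-addition suppresses enolisation and β-hydride reduction and takes the ketone ahead of the ester; attack anti to the angular methyl (α face) sets C4 with β-OH and α-isopropyl.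

Step 5
Reactants: 8 methyl (3R,8aR)-3-hydroxy-8a-methyl-3-(propan-2-yl)-1,2,3,5,8,8a-hexahydroazulene-6-carboxylate
Product: 9 (3R,8aR)-6-(hydroxymethyl)-8a-methyl-3-(propan-2-yl)-1,2,3,5,8,8a-hexahydroazulen-3-ol
Conditions: i-Bu2AlH (3.5 equiv), CH2Cl2, −78 → 0 °C; aq potassium sodium tartrate
Reagents that add atoms: none
Why: Hydride 1,2-reduction of the conjugated ester by i-Bu2AlH gives the primary allylic alcohol without touching either alkene or any stereocentre.

Step 6
Reactants: 9 (3R,8aR)-6-(hydroxymethyl)-8a-methyl-3-(propan-2-yl)-1,2,3,5,8,8a-hexahydroazulen-3-ol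
Product: 10 (3R,8aR)-3-hydroxy-8a-methyl-3-(propan-2-yl)-1,2,3,5,8,8a-hexahydroazulene-6-carbaldehyde
Conditions: MnO2 (15 equiv), CH2Cl2, rt
Reagents that add atoms: none
Why: MnO2 allylic oxidation converts only the primary allylic alcohol to the enal under neutral conditions; the tertiary alcohol cannot be oxidised and no stereocentre is involved.

Step 7
Reactants: 10 (3R,8aR)-3-hydroxy-8a-methyl-3-(propan-2-yl)-1,2,3,5,8,8a-hexahydroazulene-6-carbaldehyde; 11 4-(acetyloxy)benzoic acid
Product: 13 (3R,3aS,4S,8aR)-6-formyl-3-hydroxy-8a-methyl-3-(propan-2-yl)-1,2,3,3a,4,5,8,8a-octahydroazulen-4-yl 4-hydroxybenzoate, via acetate-protected ester 12 (not isolated)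
Conditions: 11 (4 equiv), 9-mesityl-3,6-di-tert-butyl-10-phenylacridinium tetrafluoroborate (5 mol%), bis(2,4,6-triisopropylphenyl) disulfide (10 mol%), 2,6-lutidine (25 mol%), ClCH2CH2Cl/MeCN (4:1), 450 nm LEDs, 23 °C, degassed; aq NaHCO3 wash; then K2CO3 (0.3 equiv), MeOH, 0 °C
Reagents that add atoms: none
Why: Proposed new method: diastereocontrolled anti-Markovnikov hydroacyloxylation of a ring-fusion trisubstituted alkene inside a skipped dienal — the excited acridinium oxidises only the electron-rich C5=C6 bond (the enal and the acetoxy-arene are too electron-poor), the carboxylate adds to the less substituted C6 to leave the tertiary C5 radical, and the hindered arenethiol formed from the disulfide transfers a hydrogen atom to C5; both new bonds are expected on the α face because the β face is screened by the syn-1,3 pair angular CH3/4β-OH while the α-isopropyl can sit pseudo-equatorial, and because hydrogen transfer cis to the new C–O bond is the usual outcome with cyclic trisubstituted alkenes (net syn addition: 6α-O, 5α-H, trans ring fusion); the closest known reaction is the acridinium/thiol photoredox anti-Markovnikov addition of carboxylic acids to simple styrenes and trisubstituted alkenes, which has not been shown on an allylic-carbinol-bearing bicyclic diene, beside an enal, or as a way to set two adjacent stereocentres; carbonate-catalysed methanolysis then removes the aryl acetate far faster than it touches the hindered alkyl benzoate.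

## Compound list

1 | 2-bromo-3-methylcyclopent-2-en-1-one | CC1=C(Br)C(=O)CC1 | starting material
2 | 2-ethenyl-4,4,5,5-tetramethyl-1,3,2-dioxaborolane (vinylboronic acid pinacol ester) | C=CB1OC(C)(C)C(C)(C)O1 | starting material
3 | 2-ethenyl-3-methylcyclopent-2-en-1-one | CC1=C(C=C)C(=O)CC1 | intermediate
4 | methyl but-3-enoate | COC(=O)CC=C | starting material
5 | methyl 2-diazobut-3-enoate | COC(=O)C(=[N+]=[N-])C=C | intermediate
6 | methyl (1S,2S)-1-ethenyl-2-(2-methyl-5-oxocyclopent-1-en-1-yl)cyclopropane-1-carboxylate (vinyl and cyclopentenyl cis) | COC(=O)[C@]1(C=C)C[C@H]1C2=C(C)CCC2=O | intermediate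
7 | methyl (8aR)-8a-methyl-3-oxo-1,2,3,5,8,8a-hexahydroazulene-6-carboxylate | COC(=O)C1=CC[C@@]2(C)CCC(=O)C2=CC1 | intermediate
8 | methyl (3R,8aR)-3-hydroxy-8a-methyl-3-(propan-2-yl)-1,2,3,5,8,8a-hexahydroazulene-6-carboxylate (OH cis to angular methyl) | COC(=O)C1=CC[C@@]2(C)CC[C@@](O)(C(C)C)C2=CC1 | intermediate
9 | (3R,8aR)-6-(hydroxymethyl)-8a-methyl-3-(propan-2-yl)-1,2,3,5,8,8a-hexahydroazulen-3-ol | OCC1=CC[C@@]2(C)CC[C@@](O)(C(C)C)C2=CC1 | intermediate
10 | (3R,8aR)-3-hydroxy-8a-methyl-3-(propan-2-yl)-1,2,3,5,8,8a-hexahydroazulene-6-carbaldehyde | O=CC1=CC[C@@]2(C)CC[C@@](O)(C(C)C)C2=CC1 | intermediate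
11 | 4-(acetyloxy)benzoic acid | CC(=O)Oc1ccc(cc1)C(=O)O | starting material
12 | (3R,3aS,4S,8aR)-6-formyl-3-hydroxy-8a-methyl-3-(propan-2-yl)-1,2,3,3a,4,5,8,8a-octahydroazulen-4-yl 4-(acetyloxy)benzoate | CC(C)[C@]1(O)CC[C@]2(C)CC=C(C=O)C[C@H](OC(=O)c3ccc(OC(C)=O)cc3)[C@H]21 | intermediate
13 | (3R,3aS,4S,8aR)-6-formyl-3-hydroxy-8a-methyl-3-(propan-2-yl)-1,2,3,3a,4,5,8,8a-octahydroazulen-4-yl 4-hydroxybenzoate (trans ring fusion, 4β-OH, 6α-ester) | CC(C)[C@]1(O)CC[C@]2(C)CC=C(C=O)C[C@H](OC(=O)c3ccc(O)cc3)[C@H]21 | target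

## Summary and risks

Total steps: 7. Longest linear sequence: 6 (steps 1, 3, 4, 5, 6, 7 from compound 1).

**Step 7 (new photoredox hydroacyloxylation).** This is the least certain step. The 4β-OH could hydrogen-bond the carboxylate and steer it to the β face of C6. The radical cation could instead lose a proton from the doubly allylic C7. The α-face preference rests on a conformational argument, not on precedent. The fallback uses known chemistry, sets out from 8 and comes back to the route at 12. BH3·SMe2 (THF, 0 °C → rt) then NaBO3·4H2O performs a concerted syn, anti-Markovnikov hydroboration–oxidation of C5=C6, sparing the electron-poor enoate, and gives methyl (3R,3aS,4S,8aR)-3,4-dihydroxy-8a-methyl-3-(propan-2-yl)-1,2,3,3a,4,5,8,8a-octahydroazulene-6-carboxylate F1. Reduction with i-Bu2AlH gives (3R,3aS,4S,8aR)-6-(hydroxymethyl)-8a-methyl-3-(propan-2-yl)-1,2,3,3a,4,5,8,8a-octahydroazulene-3,4-diol F2. MnO2 then gives (3R,3aS,4S,8aR)-3,4-dihydroxy-8a-methyl-3-(propan-2-yl)-1,2,3,3a,4,5,8,8a-octahydroazulene-6-carbaldehyde F3. Acylation of the secondary C6–OH (the tertiary OH is inert) with 4-acetoxybenzoyl chloride, Et3N and DMAP in CH2Cl2 gives 12, and the K2CO3/MeOH stage of step 7 then gives 13.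

**Step 3 ([4+3]).** The vinyl group of 3 is cross-conjugated to a ketone and may be too weak a nucleophile for the carbenoid, which would then dimerise or close to the pyrazole. The Cope step must also place a methyl group inside the boat. The fallback sets out from 3 and comes back at 7. Ketalisation with 1,2-bis(trimethylsilyloxy)ethane and catalytic TMSOTf (CH2Cl2, −78 °C) gives the electron-rich diene 6-ethenyl-7-methyl-1,4-dioxaspiro[4.4]non-6-ene F4. The same Rh2(S-DOSP)4 cyclopropanation/Cope with 5 gives methyl (8a'R)-8a'-methyl-1',2',8',8a'-tetrahydro-5'H-spiro[[1,3]dioxolane-2,3'-azulene]-6'-carboxylate F5. PPTS in acetone/H2O then returns 7.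

**Step 4 (isopropyl addition).** Isopropyl organometallics can enolise or reduce a hindered enone, and facial control by a 1,3-related angular methyl may be only moderate. The fallback sets out from 7 and comes back at 8. CH2=C(CH3)MgBr with CeCl3 (THF, −78 °C), a smaller sp2 nucleophile with no β-hydrogen, gives methyl (3R,8aR)-3-hydroxy-8a-methyl-3-(prop-1-en-2-yl)-1,2,3,5,8,8a-hexahydroazulene-6-carboxylate F6. Hydrogenation of only the 1,1-disubstituted alkene with RhCl(PPh3)3 and H2 (1 atm, benzene) returns 8; the C4 epimers, if formed, are separated at this stage.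

Further compounds
F1 | step 7 | methyl (3R,3aS,4S,8aR)-3,4-dihydroxy-8a-methyl-3-(propan-2-yl)-1,2,3,3a,4,5,8,8a-octahydroazulene-6-carboxylate | CC(C)[C@]1(O)CC[C@]2(C)CC=C(C(=O)OC)C[C@H](O)[C@H]21
F2 | step 7 | (3R,3aS,4S,8aR)-6-(hydroxymethyl)-8a-methyl-3-(propan-2-yl)-1,2,3,3a,4,5,8,8a-octahydroazulene-3,4-diol | CC(C)[C@]1(O)CC[C@]2(C)CC=C(CO)C[C@H](O)[C@H]21
F3 | step 7 | (3R,3aS,4S,8aR)-3,4-dihydroxy-8a-methyl-3-(propan-2-yl)-1,2,3,3a,4,5,8,8a-octahydroazulene-6-carbaldehyde | CC(C)[C@]1(O)CC[C@]2(C)CC=C(C=O)C[C@H](O)[C@H]21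
F4 | step 3 | 6-ethenyl-7-methyl-1,4-dioxaspiro[4.4]non-6-ene | CC1=C(C=C)C2(CC1)OCCO2
F5 | step 3 | methyl (8a'R)-8a'-methyl-1',2',8',8a'-tetrahydro-5'H-spiro[[1,3]dioxolane-2,3'-azulene]-6'-carboxylate | COC(=O)C1=CC[C@@]2(C)CCC3(OCCO3)C2=CC1
F6 | step 4 | methyl (3R,8aR)-3-hydroxy-8a-methyl-3-(prop-1-en-2-yl)-1,2,3,5,8,8a-hexahydroazulene-6-carboxylate | COC(=O)C1=CC[C@@]2(C)CC[C@@](O)(C(C)=C)C2=CC1
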